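**Retrosynthetic overview**

1. Ester C3–O bond: Mitsunobu inversion of the allylic alcohol with 3,4-dihydroxybenzoic acid (catechol → bromination → hydroxycarbonylation), then para-selective O-methylation as the last step.
2. C3 carbinol: CBS reduction of the racemic 2-methyl enone run as a reductive kinetic resolution, which fixes the absolute configuration. The enone comes from a methyl enol ether (DDQ), and the C5 carbinol from methyl addition to a cycloheptanone.
3. Key step: the seven-membered ring is closed by a radical cascade. A primary alkyl radical captures CO, and the acyl radical cyclizes 7-endo onto a 1,4-cyclohexadiene. This forms C5–C6 and C4a–C5, CO becomes C5, and H-atom transfer gives the cis ring fusion.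
4. Radical precursor from o-cresol: O-methylation, para Friedel–Crafts alkylation with 4-methylpent-3-en-1-ol, Birch reduction, Appel bromination.
5. Ring order: six-membered ring first (arene, then Birch diene), seven-membered ring second.

Convention and assumption: positions are numbered as in benzo[7]annulene (C3 carries the ester, C4a/C9a are the ring-fusion carbons, C5 is the tertiary carbinol). The bicyclic intermediates before the CBS step are racemic, and their SMILES show the enantiomer that is carried forward.

**Route**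

Step 1
Reactants: 1 o-cresol
Product: 2 2-methylanisole
Conditions: MeI, K2CO3, acetone, reflux
Reagents that add atoms: iodomethane, CI
Why: Williamson O-methylation of the phenoxide installs the methyl ether that the later Birch reduction needs; no stereocenter.

Step 2
Reactants: 2 2-methylanisole; 3 4-methylpent-3-en-1-ol
Product: 5 4-(4-methoxy-3-methylphenyl)-4-methylpentan-1-ol, via 2,2-dimethyltetrahydrofuran 4 (not isolated)
Conditions: TfOH (10 mol %), HFIP, 50 °C, 2 (3 equiv)
Reagents that add atoms: none
Why: Friedel–Crafts hydroarylation in which the tertiary cation from the trisubstituted alkene (held reversibly as cyclic ether 4) alkylates 2 para to the methoxy group, the only activated position open to a tertiary electrophile; no stereocenter.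

Step 3
Reactants: 5 4-(4-methoxy-3-methylphenyl)-4-methylpentan-1-ol
Product: 6 4-(4-methoxy-5-methylcyclohexa-1,4-dien-1-yl)-4-methylpentan-1-ol
Conditions: Li, NH3 (l), THF, t-BuOH, −78 to −33 °C; then NH4Cl
Reagents that add atoms: none
Why: Birch reduction of the anisole keeps both double bonds on the substituted carbons (the enol ether C=C carrying OMe and Me, and the C=C carrying the tert-alkyl group) and leaves the primary alcohol untouched; no stereocenter.

Step 4
Reactants: 6 4-(4-methoxy-5-methylcyclohexa-1,4-dien-1-yl)-4-methylpentan-1-ol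
Product: 7 1-(5-bromo-2-methylpentan-2-yl)-4-methoxy-5-methylcyclohexa-1,4-diene
Conditions: CBr4, PPh3, imidazole, CH2Cl2, 0 °C
Reagents that add atoms: tetrabromomethane, BrC(Br)(Br)Br
Why: Appel bromination of the primary alcohol under buffered, non-acidic conditions that spare the acid-labile enol ether; no stereocenter.

Step 5
Reactants: 7 1-(5-bromo-2-methylpentan-2-yl)-4-methoxy-5-methylcyclohexa-1,4-diene
Product: 9 rac-(4aR,9aS)-3-methoxy-2,9,9-trimethyl-1,4,4a,6,7,8,9,9a-octahydro-5H-benzo[7]annulen-5-one, via acyl radical 8 (not isolated)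
Conditions: CO (80 atm), (Me3Si)3SiH (slow addition), AIBN (cat.), benzene (0.01 M), 80 °C
Reagents that add atoms: carbon monoxide, [C-]#[O+]
Why: Proposed new method: bromine abstraction by the silyl radical gives a primary alkyl radical that should capture CO under pressure faster than it cyclizes; the nucleophilic acyl radical 8 then closes 7-endo onto the CH carbon of the trisubstituted ring alkene (the fully substituted carbon is blocked), and the resulting tertiary radical takes hydrogen from the silane on the face opposite the new C4a–C5 bond, which sets the cis ring fusion (racemic); the closest known reactions are silane- or stannane-mediated radical carbonylation–cyclization of alkenyl halides and 7-endo cyclizations of acyl radicals made from acyl selenides.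

Step 6
Reactants: 9 rac-(4aR,9aS)-3-methoxy-2,9,9-trimethyl-1,4,4a,6,7,8,9,9a-octahydro-5H-benzo[7]annulen-5-one
Product: 10 rac-(4aR,5S,9aS)-3-methoxy-2,5,9,9-tetramethyl-4,4a,5,6,7,8,9,9a-octahydro-1H-benzo[7]annulen-5-ol
Conditions: MeMgBr, CeCl3, THF, −78 °C
Reagents that add atoms: methylmagnesium bromide, C[Mg]Br
Why: Organocerium 1,2-addition (Imamoto conditions) avoids enolization of the epimerizable ketone, and methyl attacks the carbonyl face anti to the C4a–C9a bond (Felkin–Anh, convex face of the cis-fused bicycle), which places the new hydroxyl trans to H-4a (5S in the 4aR series).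

Step 7
Reactants: 10 rac-(4aR,5S,9aS)-3-methoxy-2,5,9,9-tetramethyl-4,4a,5,6,7,8,9,9a-octahydro-1H-benzo[7]annulen-5-ol
Product: 11 rac-(4aR,5S,9aS)-5-hydroxy-2,5,9,9-tetramethyl-4,4a,5,6,7,8,9,9a-octahydro-3H-benzo[7]annulen-3-one
Conditions: DDQ, CH2Cl2/H2O (20:1), 0 °C to rt
Reagents that add atoms: water, O
Why: DDQ dehydrogenation of the enol ether, in which hydride abstraction from the ring CH2 next to the methyl-bearing enol carbon gives an oxygen-stabilized cation that water hydrolyses to the 2-methyl enone (the outcome of a Saegusa oxidation), with no stereocenter touched.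

Step 8
Reactants: 11 rac-(4aR,5S,9aS)-5-hydroxy-2,5,9,9-tetramethyl-4,4a,5,6,7,8,9,9a-octahydro-3H-benzo[7]annulen-3-one
Product: 12 (3S,4aR,5S,9aS)-2,5,9,9-tetramethyl-4,4a,5,6,7,8,9,9a-octahydro-3H-benzo[7]annulene-3,5-diol
Conditions: (R)-2-methyl-CBS-oxazaborolidine (20 mol %), catecholborane (0.6 equiv), toluene, −78 °C, stopped near 50% conversion; chromatography
Reagents that add atoms: none
Why: Corey–Bakshi–Shibata reduction used as a reductive kinetic resolution, in which catalyst control and substrate control (hydride to the face away from the seven-membered ring) coincide for the (4aR,5S,9aS) ketone and give the 3S alcohol, while the mirror-image ketone is mismatched and is recovered.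

Step 9
Reactants: 13 catechol
Product: 14 4-bromobenzene-1,2-diol
Conditions: NBS, HBF4·OEt2 (cat.), MeCN, −30 °C to rt
Reagents that add atoms: N-bromosuccinimide, O=C1CCC(=O)N1Br
Why: Acid-promoted electrophilic aromatic bromination goes para to one hydroxyl group of catechol; no stereocenter.

Step 10
Reactants: 14 4-bromobenzene-1,2-diol
Product: 15 3,4-dihydroxybenzoic acid
Conditions: Pd(OAc)2 (3 mol %), Xantphos (6 mol %), CO (1 atm), K2CO3, H2O/1,4-dioxane, 90 °C; then aq. HCl
Reagents that add atoms: carbon monoxide, [C-]#[O+]; water, O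
Why: Palladium-catalysed hydroxycarbonylation (Heck-type carbonylation) of the aryl bromide with water as the nucleophile gives the benzoic acid; no stereocenter.

Step 11
Reactants: 12 (3S,4aR,5S,9aS)-2,5,9,9-tetramethyl-4,4a,5,6,7,8,9,9a-octahydro-3H-benzo[7]annulene-3,5-diol; 15 3,4-dihydroxybenzoic acid
Product: 16 (3R,4aR,5S,9aS)-5-hydroxy-2,5,9,9-tetramethyl-4,4a,5,6,7,8,9,9a-octahydro-3H-benzo[7]annulen-3-yl 3,4-dihydroxybenzoate
Conditions: PPh3, DIAD, THF, 0 °C to rt
Reagents that add atoms: none
Why: Mitsunobu esterification, in which the carboxylic acid (far more acidic than the phenols or the tertiary alcohol) displaces the activated secondary allylic oxygen by SN2 from the open face and inverts C3 from S to R.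

Step 12
Reactants: 16 (3R,4aR,5S,9aS)-5-hydroxy-2,5,9,9-tetramethyl-4,4a,5,6,7,8,9,9a-octahydro-3H-benzo[7]annulen-3-yl 3,4-dihydroxybenzoate
Product: 17 target (3R,4aR,5S,9aS)-5-hydroxy-2,5,9,9-tetramethyl-4,4a,5,6,7,8,9,9a-octahydro-3H-benzo[7]annulen-3-yl 3-hydroxy-4-methoxybenzoate
Conditions: MeI (1.05 equiv), Li2CO3, DMF, 40 °C
Reagents that add atoms: iodomethane, CI
Why: Williamson methylation under weak base is selective for the 4-hydroxyl group, whose phenoxide is stabilized by the para ester carbonyl, and leaves the 3-hydroxyl and the tertiary alcohol free; no stereocenter changes.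

**Compound list**

1 | o-cresol (2-methylphenol) | Cc1ccccc1O | starting material
2 | 2-methylanisole (1-methoxy-2-methylbenzene) | COc1ccccc1C | intermediate
3 | 4-methylpent-3-en-1-ol | CC(C)=CCCO | starting material
4 | 2,2-dimethyltetrahydrofuran (not isolated) | CC1(C)CCCO1 | intermediate
5 | 4-(4-methoxy-3-methylphenyl)-4-methylpentan-1-ol | COc1ccc(cc1C)C(C)(C)CCCO | intermediate
6 | 4-(4-methoxy-5-methylcyclohexa-1,4-dien-1-yl)-4-methylpentan-1-ol | COC1=C(C)CC(=CC1)C(C)(C)CCCO | intermediate
7 | 1-(5-bromo-2-methylpentan-2-yl)-4-methoxy-5-methylcyclohexa-1,4-diene | COC1=C(C)CC(=CC1)C(C)(C)CCCBr | intermediate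
8 | 5-(4-methoxy-5-methylcyclohexa-1,4-dien-1-yl)-5-methylhexanoyl radical (not isolated) | COC1=C(C)CC(=CC1)C(C)(C)CCC[C]=O | intermediate
9 | rac-(4aR,9aS)-3-methoxy-2,9,9-trimethyl-1,4,4a,6,7,8,9,9a-octahydro-5H-benzo[7]annulen-5-one (cis-fused) | COC1=C(C)C[C@H]2[C@@H](C1)C(=O)CCCC2(C)C | intermediate
10 | rac-(4aR,5S,9aS)-3-methoxy-2,5,9,9-tetramethyl-4,4a,5,6,7,8,9,9a-octahydro-1H-benzo[7]annulen-5-ol | COC1=C(C)C[C@H]2[C@@H](C1)[C@@](C)(O)CCCC2(C)C | intermediate
11 | rac-(4aR,5S,9aS)-5-hydroxy-2,5,9,9-tetramethyl-4,4a,5,6,7,8,9,9a-octahydro-3H-benzo[7]annulen-3-one | O=C1C[C@@H]2[C@H](C=C1C)C(C)(C)CCC[C@]2(C)O | intermediate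
12 | (3S,4aR,5S,9aS)-2,5,9,9-tetramethyl-4,4a,5,6,7,8,9,9a-octahydro-3H-benzo[7]annulene-3,5-diol | O[C@H]1C[C@@H]2[C@H](C=C1C)C(C)(C)CCC[C@]2(C)O | intermediate
13 | catechol (benzene-1,2-diol) | Oc1ccccc1O | starting material
14 | 4-bromobenzene-1,2-diol | Oc1ccc(Br)cc1O | intermediate
15 | 3,4-dihydroxybenzoic acid | OC(=O)c1ccc(O)c(O)c1 | intermediate
16 | (3R,4aR,5S,9aS)-5-hydroxy-2,5,9,9-tetramethyl-4,4a,5,6,7,8,9,9a-octahydro-3H-benzo[7]annulen-3-yl 3,4-dihydroxybenzoate | Oc1ccc(C(=O)O[C@@H]2C[C@@H]3[C@H](C=C2C)C(C)(C)CCC[C@]3(C)O)cc1O | intermediate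
17 | (3R,4aR,5S,9aS)-5-hydroxy-2,5,9,9-tetramethyl-4,4a,5,6,7,8,9,9a-octahydro-3H-benzo[7]annulen-3-yl 3-hydroxy-4-methoxybenzoate | COc1ccc(C(=O)O[C@@H]2C[C@@H]3[C@H](C=C2C)C(C)(C)CCC[C@]3(C)O)cc1O | target

**Step count and risks**

Total steps: 12. Longest linear sequence: 10 (steps 1–8, 11, 12).

The three steps most likely to fail are steps 5, 7 and 8.

For step 5, the primary radical may cyclize directly before it captures CO, or the acyl radical may be reduced to the aldehyde. The fallback makes the acyl radical directly and brings in the carbonyl carbon by a polar step. It sets out from 7. Mg in THF gives [4-(4-methoxy-5-methylcyclohexa-1,4-dien-1-yl)-4-methylpentyl]magnesium bromide F1. CO2 followed by cold dilute HCl (to pH 4) gives 5-(4-methoxy-5-methylcyclohexa-1,4-dien-1-yl)-5-methylhexanoic acid F2. PhSeSePh and PBu3 in CH2Cl2 give Se-phenyl 5-(4-methoxy-5-methylcyclohexa-1,4-dien-1-yl)-5-methylhexaneselenoate F3. (Me3Si)3SiH and AIBN in dilute benzene at 80 °C then generate acyl radical 8 without an alkyl radical precursor, and the route is rejoined at 9.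

For step 7, DDQ may abstract hydride at the wrong allylic site or over-oxidize. The fallback replaces hydride abstraction by ionic bromination and elimination. It sets out from 10. NBS in THF/H2O at 0 °C gives rac-(4aR,5S,9aS)-2-bromo-5-hydroxy-2,5,9,9-tetramethyl-1,2,4,4a,5,6,7,8,9,9a-decahydro-3H-benzo[7]annulen-3-one F4 as a mixture of C2 epimers. Li2CO3 and LiBr in DMF at 110 °C eliminate HBr toward the ring CH2, and the route is rejoined at 11.

For step 8, the mismatched ketone enantiomer may still be reduced and erode the enantiomeric purity. The fallback uses a non-selective reduction followed by enzymatic resolution. It sets out from 11. NaBH4 and CeCl3·7H2O in MeOH at −78 °C give the racemic cis-diol, that is 12 together with its enantiomer (3R,4aS,5R,9aR)-2,5,9,9-tetramethyl-4,4a,5,6,7,8,9,9a-octahydro-3H-benzo[7]annulene-3,5-diol F5. Burkholderia cepacia lipase with vinyl acetate in MTBE should acetylate the 3R enantiomer (Kazlauskas rule) to (3R,4aS,5R,9aR)-5-hydroxy-2,5,9,9-tetramethyl-4,4a,5,6,7,8,9,9a-octahydro-3H-benzo[7]annulen-3-yl acetate F6 and leave 12, where the route is rejoined.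

**Further compounds**

F1 | step 5 | [4-(4-methoxy-5-methylcyclohexa-1,4-dien-1-yl)-4-methylpentyl]magnesium bromide | COC1=C(C)CC(=CC1)C(C)(C)CCC[Mg]Br
F2 | step 5 | 5-(4-methoxy-5-methylcyclohexa-1,4-dien-1-yl)-5-methylhexanoic acid | COC1=C(C)CC(=CC1)C(C)(C)CCCC(O)=O
F3 | step 5 | Se-phenyl 5-(4-methoxy-5-methylcyclohexa-1,4-dien-1-yl)-5-methylhexaneselenoate | COC1=C(C)CC(=CC1)C(C)(C)CCCC(=O)[Se]c1ccccc1
F4 | step 7 | rac-(4aR,5S,9aS)-2-bromo-5-hydroxy-2,5,9,9-tetramethyl-1,2,4,4a,5,6,7,8,9,9a-decahydro-3H-benzo[7]annulen-3-one (C2 epimers) | O=C1C[C@@H]2[C@H](CC1(C)Br)C(C)(C)CCC[C@]2(C)O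
F5 | step 8 | (3R,4aS,5R,9aR)-2,5,9,9-tetramethyl-4,4a,5,6,7,8,9,9a-octahydro-3H-benzo[7]annulene-3,5-diol | O[C@@H]1C[C@H]2[C@@H](C=C1C)C(C)(C)CCC[C@@]2(C)O
F6 | step 8 | (3R,4aS,5R,9aR)-5-hydroxy-2,5,9,9-tetramethyl-4,4a,5,6,7,8,9,9a-octahydro-3H-benzo[7]annulen-3-yl acetate | CC(=O)O[C@@H]1C[C@H]2[C@@H](C=C1C)C(C)(C)CCC[C@@]2(C)O
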